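The runs are calculated on assumed constants; scatter was added.

Read these two runs for the gap, the part of the charge that is not yet D.

| flask | X | remark | time |
|---|---|---|---|
| Friday's | 23 mM | the very flask that is asked about, followed so far |  |
| Thursday's | 12 mM | run made earlier |  |
| flask | 23 mM |  | 12 h |

Friday's run (percent of the X charged)

| time / min | D / % | J / % | X / % |
|---|---|---|---|
| 10.0 | 25 | 16 | 25 |
| 15.0 | 25 | 18 | 19 |
| 30.0 | 43 | 9 | 17 |
| 50.0 | 54 | 7 | 10 |
| 80.0 | 71 | 4 | 11 |
| 120 | 86 | 2 | 6 |

Thursday's run (percent of the X charged)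

| time / h | D / % | J / % | X / % |
|---|---|---|---|
| 0.333 | 32 | 12 | 20 |
| 1.00 | 62 | 8 | 14 |
| 1.50 | 72 | 3 | 6 |
| 2.50 | 91 | 3 | 3 |
| 4.00 | 98 | 1 | 4 |
| 5.00 | 98 | 3 | 0 |

(readings scatter by 2 percentage points)



* ratio of D to J at 30 s
* ratio of D to J at 12 h
* which of D and J there is more of at 12 h

Late in each run the gap halves at a steady pace. Friday's gap falls from 57.0% at 30.0 min to 14.0% at 120 min, and Thursday's from 68.0% at 0.333 h to 9.00% at 2.50 h. So we reckon:

Friday: 0.741 h

Thursday: 0.743 h

This fill half-life, the time the gap takes to halve, comes out alike at 23 mM and 12 mM, so we take the flask as first order in the charge.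

Now the curve. At the start we let D gain at that pace, 0.780% of the charge by 30 s. No reading shows J that early, so as a rough assumption we book J at its first reading in Friday's run, 16% at 10.0 min, and our early ratio is:

D over J = 0.0487

By 10.0 min D already leads J, 25% against 16%, so the crossing lies earlier. J reads 18% at 15.0 min and 9% at 30.0 min, so its knee is behind us there. The time 12 h is 16.2 fill half-lives, so D stands on its level. Thursday's late J reads 1% and 3% beside D at 98%, so our end ratio is near 49.0, open upward, with a scatter of 2 percentage points.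

The forecast gave 1 (0.5 to 1.8) at 30 s, above our figure, and 50 (25 to 400) at 12 h, with D ahead: “J peaks early, then decays, so it is a kinetic product that drains towards D”.

The flask gives 0.0957 and 164, with D ahead.

    X ⇌ E (K = 0.890, k = 0.00100 /s)
    J ⇌ D (k = 4.20 × 10⁻⁴ /s)
    X ⇌ J (K = 0.530, k = 0.0130 /s)
    J ⇌ G (K = 1.80, k = 0.00590 /s)
    X ⇌ D (K = 87.0, k = 7.30 × 10⁻⁴ /s)

The fill half-life runs on in Friday's flask: from the reading at 30.0 min it puts D at 70.4% at 1.20 h, and the flask holds 69.1%. The flask at 9.2 mM ends with D at 96.3% and the ratio at 164. The early ratio in Friday's flask rests in part on the path from X to D, both ways: the run without that path moves it at 30 s from 0.0957 to 0.00773.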